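**Retrosynthetic overview**
- Feature: on ring A the free 7-OH is ortho to C6, and C6 carries the benzylic stereocentre C2' of the piperidine (flavone numbering, piperidine atoms primed). The unit O7–C7–C6–C2' can therefore be drawn as an ortho-quinone methide with C7=O and C6=C2'.
- Ring C is cut last. O1–C2 comes from 6-endo closure of a 2-hydroxyaryl ynone. C4–C4a comes from lithiation of C4a between the 5-OMe and the MOM-protected O1, then acylation with the Weinreb amide of phenylpropiolic acid, which brings ring B.
- N-CH3 goes back to N-CO2CH3, and the piperidine is cut at N1'–C2'. A chiral phosphoric acid converts a racemic ortho-hydroxybenzylic alcohol bearing a tethered methyl carbamate into the quinone methide and guides nitrogen onto one face of C2'.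
- The carbinol comes from phloroglucinol and 5-aminopentanoic acid by C-acylation, MOM on the para oxygen, methyl on one ortho oxygen and hydride reduction.
- Order of rings: ring A (bought), piperidine (step 6), ring C (step 12).

Key step: step 6

Assumption: the sense of induction of the new closure cannot be derived from a close analogue, so (R)-TRIP is written as the catalyst that leads to (2S)-9. If it leads to the (2R) series, (S)-TRIP takes its place and nothing else changes.

**Step 1**
Reactants: 1 5-aminopentanoic acid
Product: 2 5-[(methoxycarbonyl)amino]pentanoic acid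
Conditions: ClCO2Me, NaOH, H2O, 0 °C → rt; then HCl (pH 2)
Reagents that add atoms: methyl chloroformate, COC(=O)Cl
Why: Schotten–Baumann N-acylation, in which the amine of the aminocarboxylate is the only nucleophile that captures the chloroformate in cold aqueous base, installs the methyl carbamate that serves as N–H donor in step 6 and as the source of the N-methyl carbon in step 7.

**Step 2**
Reactants: 2 5-[(methoxycarbonyl)amino]pentanoic acid; 3 phloroglucinol
Product: 4 methyl N-[5-oxo-5-(2,4,6-trihydroxyphenyl)pentyl]carbamate
Conditions: BF3·OEt2 (solvent and promoter), 80 °C; then aq. NaOAc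
Reagents that add atoms: none
Why: Friedel–Crafts C-acylation of phloroglucinol with a free carboxylic acid in BF3·OEt2 is a standard entry to acylphloroglucinols, the three ring positions being equivalent, the first acyl group deactivating the ring against a second, and a methyl carbamate tolerating the Lewis acid.

**Step 3**
Reactants: 4 methyl N-[5-oxo-5-(2,4,6-trihydroxyphenyl)pentyl]carbamate
Product: 5 methyl N-{5-[2,6-dihydroxy-4-(methoxymethoxy)phenyl]-5-oxopentyl}carbamate
Conditions: MOMCl (1.0 equiv), i-Pr2NEt, THF, −10 → 0 °C
Reagents that add atoms: chloromethyl methyl ether, COCCl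
Why: Williamson-type O-alkylation under weak base should take the hydroxyl para to the ketone first, because it is the most acidic one and is not drawn into hydrogen bonding with the carbonyl, and this oxygen later becomes O1 and the director of the metalation.

**Step 4**
Reactants: 5 methyl N-{5-[2,6-dihydroxy-4-(methoxymethoxy)phenyl]-5-oxopentyl}carbamate
Product: 6 methyl N-{5-[2-hydroxy-6-methoxy-4-(methoxymethoxy)phenyl]-5-oxopentyl}carbamate
Conditions: Me2SO4 (1.05 equiv), K2CO3, acetone, 50 °C
Reagents that add atoms: dimethyl sulfate, COS(=O)(=O)OC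
Why: in this classical O-methylation of a 2,6-dihydroxyaryl ketone the two ortho hydroxyls are equivalent, the survivor is locked in a strong chelate with C=O after the first alkylation and resists a second, and K2CO3 does not deprotonate the carbamate N–H.

**Step 5**
Reactants: 6 methyl N-{5-[2-hydroxy-6-methoxy-4-(methoxymethoxy)phenyl]-5-oxopentyl}carbamate
Product: 7 methyl N-{5-hydroxy-5-[2-hydroxy-6-methoxy-4-(methoxymethoxy)phenyl]pentyl}carbamate (racemic carbinol, used at once without acidic silica)
Conditions: NaBH4 (excess), THF–MeOH, 0 °C; cold pH 7 NaH2PO4/Na2HPO4 buffer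
Reagents that add atoms: none
Why: borohydride 1,2-reduction of the aryl ketone leaves carbamate and MOM acetal untouched, the low temperature and neutral quench keep the electron-rich ortho-hydroxybenzylic alcohol from ionising, and the new carbinol centre is left racemic on purpose because step 6 erases it.

**Step 6**
Reactants: 7 methyl N-{5-hydroxy-5-[2-hydroxy-6-methoxy-4-(methoxymethoxy)phenyl]pentyl}carbamate (racemic)
Product: 9 methyl (2S)-2-[2-hydroxy-6-methoxy-4-(methoxymethoxy)phenyl]piperidine-1-carboxylate, via ortho-quinone methide 8 (not isolated)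
Conditions: (R)-TRIP [(R)-3,3'-bis(2,4,6-triisopropylphenyl)-1,1'-binaphthyl-2,2'-diyl hydrogen phosphate] (10 mol %), 5 Å molecular sieves, toluene (0.02 M), −30 °C
Reagents that add atoms: none
Why: Proposed new method: the phosphoric acid protonates the benzylic hydroxyl of 7 and, pushed by O7, the 5-OMe and the para OMOM oxygen, water leaves to give the planar ortho-quinone methide 8 (C7=O, C6=C2'), so both enantiomers of 7 converge on one achiral intermediate before the tethered carbamate nitrogen adds to C2' and ring A rearomatises. The closest known reaction types are the chiral phosphoric acid-catalysed conjugate additions of external nucleophiles to ortho-quinone methides generated in situ from ortho-hydroxybenzyl alcohols, and the racemic acid-catalysed dehydrative cyclisation of carbamates onto benzylic alcohols; their union in an enantioselective closure by a tethered carbamate has not been shown. The piperidine closes in a 6-exo-trig mode, N1' attacking C2' while the C2'=C6 double bond stays outside the new ring, through a chair-like array of the four methylene groups. C2' is controlled by the catalyst alone: its P–OH binds the quinone methide oxygen O7 and its P=O accepts the carbamate N–H, so both partners sit in the pocket between the two 2,4,6-triisopropylphenyl groups and nitrogen should reach only one face of C2'. The step needs a single quinone methide geometry, which the 5-OMe secures by pushing the chain to the side of C7=O (Z), and it needs the catalysed path to outrun uncatalysed ionisation, which low temperature, dilution and sieves serve. A 1,5-hydrogen shift of 8 to the ortho-hydroxystyrene is no dead end, because the acid can reprotonate it to 8, and neither the MOM acetal nor the product carbamate should ionise under so weak an acid at this temperature.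

**Step 7**
Reactants: 9 methyl (2S)-2-[2-hydroxy-6-methoxy-4-(methoxymethoxy)phenyl]piperidine-1-carboxylate
Product: 10 3-methoxy-5-(methoxymethoxy)-2-[(2S)-1-methylpiperidin-2-yl]phenol
Conditions: LiAlH4 (excess), THF, 0 → 60 °C; aq. potassium sodium tartrate
Reagents that add atoms: none
Why: LiAlH4 reduction of a carbamate to the N-methyl amine (hydride addition, loss of methoxide, reduction of the iminium ion) leaves the aryl ethers and the MOM acetal alone, holds the phenol as an aluminium phenoxide and breaks no bond at C2'.

**Step 8**
Reactants: 10 3-methoxy-5-(methoxymethoxy)-2-[(2S)-1-methylpiperidin-2-yl]phenol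
Product: 11 (2S)-2-{2-methoxy-4-(methoxymethoxy)-6-[(triisopropylsilyl)oxy]phenyl}-1-methylpiperidine
Conditions: TIPSCl, imidazole, DMF, 40 °C
Reagents that add atoms: triisopropylsilyl chloride, CC(C)[Si](Cl)(C(C)C)C(C)C
Why: standard phenol silylation, run with the chloride because silyl triflates attack MOM acetals, masks O7, closes the retro-aza-Michael channel that could scramble C2' and places a bulky, poorly coordinating group next to C8.

**Step 9**
Reactants: 12 phenylpropiolic acid
Product: 13 N-methoxy-N-methyl-3-phenylprop-2-ynamide
Conditions: DCC, MeNHOMe·HCl, Et3N, CH2Cl2, 0 °C → rt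
Reagents that add atoms: N,O-dimethylhydroxylamine hydrochloride, CNOC.Cl
Why: carbodiimide amide coupling of an alkynoic acid gives the Weinreb amide under conditions mild enough to spare the triple bond.

**Step 10**
Reactants: 11 (2S)-2-{2-methoxy-4-(methoxymethoxy)-6-[(triisopropylsilyl)oxy]phenyl}-1-methylpiperidine; 13 N-methoxy-N-methyl-3-phenylprop-2-ynamide
Product: 16 1-{2-methoxy-6-(methoxymethoxy)-3-[(2S)-1-methylpiperidin-2-yl]-4-[(triisopropylsilyl)oxy]phenyl}-3-phenylprop-2-yn-1-one, via aryllithium 14 (not isolated), via tetrahedral lithium adduct 15 (not isolated)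
Conditions: n-BuLi, TMEDA, THF, −40 → 0 °C; 13, −78 °C; AcOH, −78 °C
Reagents that add atoms: none
Why: directed ortho-metalation followed by Weinreb ketone synthesis should work because C4a–H lies between two coordinating oxygens (5-OMe and OMOM) while the only other ring hydrogen, C8–H, is shielded by the TIPS group, the chelated adduct 15 blocks a second addition, and the cold acetic acid quench protonates the released MeNHOMe before it can add to the ynone.

**Step 11**
Reactants: 16 1-{2-methoxy-6-(methoxymethoxy)-3-[(2S)-1-methylpiperidin-2-yl]-4-[(triisopropylsilyl)oxy]phenyl}-3-phenylprop-2-yn-1-one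
Product: 17 1-{6-hydroxy-2-methoxy-3-[(2S)-1-methylpiperidin-2-yl]-4-[(triisopropylsilyl)oxy]phenyl}-3-phenylprop-2-yn-1-one
Conditions: p-TsOH·H2O (1.3 equiv, one to hold the amine as its salt), MeOH–CH2Cl2, 35 °C; aq. NaHCO3
Reagents that add atoms: none
Why: acid-catalysed acetal exchange with methanol removes a MOM group that the neighbouring carbonyl makes especially labile, the aryl TIPS and methyl ethers withstand the conditions, and the non-nucleophilic sulfonate does not add to the ynone.

**Step 12**
Reactants: 17 1-{6-hydroxy-2-methoxy-3-[(2S)-1-methylpiperidin-2-yl]-4-[(triisopropylsilyl)oxy]phenyl}-3-phenylprop-2-yn-1-one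
Product: 19 5-methoxy-6-[(2S)-1-methylpiperidin-2-yl]-2-phenyl-7-[(triisopropylsilyl)oxy]-4H-chromen-4-one, via enaminone 18 (not isolated)
Conditions: Et2NH, EtOH, rt → 50 °C
Reagents that add atoms: none
Why: in this amine-mediated flavone closure, conjugate addition of Et2NH turns the ynone into the β-enaminone 18, where the phenol oxygen can only attack C2 by addition–elimination with loss of the amine, so ring C forms in the 6-endo sense and the 5-exo path to the aurone is shut.

**Step 13**
Reactants: 19 5-methoxy-6-[(2S)-1-methylpiperidin-2-yl]-2-phenyl-7-[(triisopropylsilyl)oxy]-4H-chromen-4-one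
Product: 20 7-hydroxy-5-methoxy-6-[(2S)-1-methylpiperidin-2-yl]-2-phenyl-4H-chromen-4-one (target)
Conditions: Bu4NF, AcOH, THF, 0 °C
Reagents that add atoms: none
Why: fluoride cleavage of the aryl silyl ether, buffered with acetic acid and kept cold, frees the 7-OH without touching the 5-OMe and without giving the 7-oxide/ammonium pair the heat it would need to open the C2'–N bond.

**Compound list**
1 | 5-aminopentanoic acid | NCCCCC(=O)O | starting material
2 | 5-[(methoxycarbonyl)amino]pentanoic acid | COC(=O)NCCCCC(=O)O | intermediate
3 | phloroglucinol (benzene-1,3,5-triol) | Oc1cc(O)cc(O)c1 | starting material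
4 | methyl N-[5-oxo-5-(2,4,6-trihydroxyphenyl)pentyl]carbamate | COC(=O)NCCCCC(=O)c1c(O)cc(O)cc1O | intermediate
5 | methyl N-{5-[2,6-dihydroxy-4-(methoxymethoxy)phenyl]-5-oxopentyl}carbamate | COC(=O)NCCCCC(=O)c1c(O)cc(OCOC)cc1O | intermediate
6 | methyl N-{5-[2-hydroxy-6-methoxy-4-(methoxymethoxy)phenyl]-5-oxopentyl}carbamate | COC(=O)NCCCCC(=O)c1c(O)cc(OCOC)cc1OC | intermediate
7 | methyl N-{5-hydroxy-5-[2-hydroxy-6-methoxy-4-(methoxymethoxy)phenyl]pentyl}carbamate, racemic | COC(=O)NCCCCC(O)c1c(O)cc(OCOC)cc1OC | intermediate
8 | methyl N-{(5Z)-5-[2-methoxy-4-(methoxymethoxy)-6-oxocyclohexa-2,4-dien-1-ylidene]pentyl}carbamate (ortho-quinone methide, not isolated) | COC(=O)NCCCC/C=C1\C(=O)C=C(OCOC)C=C1OC | intermediate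
9 | methyl (2S)-2-[2-hydroxy-6-methoxy-4-(methoxymethoxy)phenyl]piperidine-1-carboxylate | COc1cc(OCOC)cc(O)c1[C@@H]2CCCCN2C(=O)OC | intermediate
10 | 3-methoxy-5-(methoxymethoxy)-2-[(2S)-1-methylpiperidin-2-yl]phenol | COc1cc(OCOC)cc(O)c1[C@@H]2CCCCN2C | intermediate
11 | (2S)-2-{2-methoxy-4-(methoxymethoxy)-6-[(triisopropylsilyl)oxy]phenyl}-1-methylpiperidine | COc1cc(OCOC)cc(O[Si](C(C)C)(C(C)C)C(C)C)c1[C@@H]2CCCCN2C | intermediate
12 | phenylpropiolic acid (3-phenylprop-2-ynoic acid) | OC(=O)C#Cc1ccccc1 | starting material
13 | N-methoxy-N-methyl-3-phenylprop-2-ynamide | CON(C)C(=O)C#Cc1ccccc1 | intermediate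
14 | {2-methoxy-6-(methoxymethoxy)-3-[(2S)-1-methylpiperidin-2-yl]-4-[(triisopropylsilyl)oxy]phenyl}lithium (not isolated) | COc1c([C@@H]2CCCCN2C)c(O[Si](C(C)C)(C(C)C)C(C)C)cc(OCOC)c1[Li] | intermediate
15 | lithium 1-[methoxy(methyl)amino]-1-{2-methoxy-6-(methoxymethoxy)-3-[(2S)-1-methylpiperidin-2-yl]-4-[(triisopropylsilyl)oxy]phenyl}-3-phenylprop-2-yn-1-olate (carbinolate centre undefined, not isolated) | COc1c([C@@H]2CCCCN2C)c(O[Si](C(C)C)(C(C)C)C(C)C)cc(OCOC)c1C([O-])(N(C)OC)C#Cc3ccccc3.[Li+] | intermediate
16 | 1-{2-methoxy-6-(methoxymethoxy)-3-[(2S)-1-methylpiperidin-2-yl]-4-[(triisopropylsilyl)oxy]phenyl}-3-phenylprop-2-yn-1-one | COc1c([C@@H]2CCCCN2C)c(O[Si](C(C)C)(C(C)C)C(C)C)cc(OCOC)c1C(=O)C#Cc3ccccc3 | intermediate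
17 | 1-{6-hydroxy-2-methoxy-3-[(2S)-1-methylpiperidin-2-yl]-4-[(triisopropylsilyl)oxy]phenyl}-3-phenylprop-2-yn-1-one | COc1c([C@@H]2CCCCN2C)c(O[Si](C(C)C)(C(C)C)C(C)C)cc(O)c1C(=O)C#Cc3ccccc3 | intermediate
18 | 3-(diethylamino)-1-{6-hydroxy-2-methoxy-3-[(2S)-1-methylpiperidin-2-yl]-4-[(triisopropylsilyl)oxy]phenyl}-3-phenylprop-2-en-1-one (alkene geometry not fixed, not isolated) | COc1c([C@@H]2CCCCN2C)c(O[Si](C(C)C)(C(C)C)C(C)C)cc(O)c1C(=O)C=C(N(CC)CC)c3ccccc3 | intermediate
19 | 5-methoxy-6-[(2S)-1-methylpiperidin-2-yl]-2-phenyl-7-[(triisopropylsilyl)oxy]-4H-chromen-4-one | COc1c([C@@H]2CCCCN2C)c(O[Si](C(C)C)(C(C)C)C(C)C)cc2oc(-c3ccccc3)cc(=O)c12 | intermediate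
20 | 7-hydroxy-5-methoxy-6-[(2S)-1-methylpiperidin-2-yl]-2-phenyl-4H-chromen-4-one | COc1c([C@@H]2CCCCN2C)c(O)cc2oc(-c3ccccc3)cc(=O)c12 | target

**Step count**
Total: 13 steps. Longest linear sequence: 12 steps (steps 1–8 and 10–13, from 5-aminopentanoic acid). Step 9 is a one-step side branch.

**Steps most likely to fail**

Step 6 (key step). Enantioface selection may be poor for three reasons.
- The very electron-rich carbinol may ionise without the catalyst and close along a racemic background path.
- The quinone methide may not hold a single geometry.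
- Material may drain away through the hydrogen shift to the styrene and through oligomerisation.

The fallback gives up asymmetric catalysis for racemic closure and resolution. It sets out from 7. An achiral acid ((PhO)2P(O)OH or Bi(OTf)3, catalytic, CH2Cl2, 0 °C) effects the known dehydrative cyclisation of a carbamate onto an activated benzylic alcohol. This gives racemic methyl 2-[2-hydroxy-6-methoxy-4-(methoxymethoxy)phenyl]piperidine-1-carboxylate F1. Preparative chromatography on a chiral stationary phase splits it into 9 and methyl (2R)-2-[2-hydroxy-6-methoxy-4-(methoxymethoxy)phenyl]piperidine-1-carboxylate F2. The route resumes at 9.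

Step 10. Deprotonation of the crowded ring may be incomplete, or it may stray to C8, where an oxygen-to-carbon silyl shift would follow and the later closure would give the isomeric 5-oxygenated, 7-methoxy flavone. The hindered aryllithium may also capture the amide slowly. The fallback fixes the metalation site with a halogen instead of relying on kinetic acidity. It sets out from 11. Electrophilic iodination (NIS, one equivalent of CF3CO2H to mask the amine as its salt, MeCN, −20 °C) should go to C4a, the less shielded of the two open positions. This gives (2S)-2-{3-iodo-2-methoxy-4-(methoxymethoxy)-6-[(triisopropylsilyl)oxy]phenyl}-1-methylpiperidine F3, whose regiochemistry can be checked before it is committed. Iodine–lithium exchange (n-BuLi, THF, −78 °C) then gives the aryllithium, and the route resumes at 14.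

Step 5. Reduction of the chelated, electron-rich ketone may be sluggish. With the phenoxide present, the benzylic oxygen may be lost in the flask, after which hydride would reduce the quinone methide to the saturated chain, or nitrogen would trap it without stereocontrol. The fallback keeps the phenoxide out of the hydride step with a protecting-group detour. It sets out from 6. Silylation of the phenol (NaH, one equivalent, TBSCl, THF, 0 °C) gives methyl N-{5-[2-(tert-butyldimethylsilyloxy)-6-methoxy-4-(methoxymethoxy)phenyl]-5-oxopentyl}carbamate F4. NaBH4 in THF–MeOH reduces it to racemic methyl N-{5-[2-(tert-butyldimethylsilyloxy)-6-methoxy-4-(methoxymethoxy)phenyl]-5-hydroxypentyl}carbamate F5, which can be stored. Bu4NF/AcOH in THF at −20 °C frees the phenol just before use, and the route resumes at 7.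

**Further compounds**
F1 | step 6 | methyl 2-[2-hydroxy-6-methoxy-4-(methoxymethoxy)phenyl]piperidine-1-carboxylate, racemic | COc1cc(OCOC)cc(O)c1C2CCCCN2C(=O)OC
F2 | step 6 | methyl (2R)-2-[2-hydroxy-6-methoxy-4-(methoxymethoxy)phenyl]piperidine-1-carboxylate | COc1cc(OCOC)cc(O)c1[C@H]2CCCCN2C(=O)OC
F3 | step 10 | (2S)-2-{3-iodo-2-methoxy-4-(methoxymethoxy)-6-[(triisopropylsilyl)oxy]phenyl}-1-methylpiperidine | COc1c([C@@H]2CCCCN2C)c(O[Si](C(C)C)(C(C)C)C(C)C)cc(OCOC)c1I
F4 | step 5 | methyl N-{5-[2-(tert-butyldimethylsilyloxy)-6-methoxy-4-(methoxymethoxy)phenyl]-5-oxopentyl}carbamate | COC(=O)NCCCCC(=O)c1c(O[Si](C)(C)C(C)(C)C)cc(OCOC)cc1OC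
F5 | step 5 | methyl N-{5-[2-(tert-butyldimethylsilyloxy)-6-methoxy-4-(methoxymethoxy)phenyl]-5-hydroxypentyl}carbamate, racemic | COC(=O)NCCCCC(O)c1c(O[Si](C)(C)C(C)(C)C)cc(OCOC)cc1OC
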